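**Retrosynthetic overview**

1. The C15–O ester bond is made last, from the silyl-protected caffeic acid 22 and the hydroxy ester 19; one fluoride step then removes every silicon group.
2. C8=C17 comes from a C8 ketone (carried as a silyl enol ether from the cycloaddition); the C4 quaternary carbon comes from a C4 ketone via enol triflate, CO insertion and reductive methylation, with CH3 entering anti to CH3-20.
3. Key disconnection: bonds C5–C6 and C9–C10 of ring B, by an endo [4+2] between ring A (bought as 3-methylcyclohex-2-enone 11: C4=O, C5=C10–CH3) and the (Z)-2-silyloxydiene 10 (C6=C7–C8(OSi)=C9, carrying C11–C15). Ring A exists first; ring B is the only ring closed and the last.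
4. Enabling feature: in ring B (C5–C6–C7–C8–C9–C10) the sp2 carbon C8 lies 1,3 to the quaternary C10 and 1,4 to C5, the C5–C10 fusion is cis (H-5 syn to CH3-20), and the C9 chain is anti to CH3-20. This is what an endo addition of a 2-oxygenated diene to the ring-A alkene C5=C10 leaves behind, and C4 sits where it can carry the activating carbonyl.
5. Diene 10 comes from (S)-citronellol (source of C13) by ozonolysis, three-carbon extension with acrolein, oxidation and silyl dienol ether formation.

Key step: step 7

Remark: atoms carry labdane numbers; the SMILES is read as (4S,5S,9R,10R,13S), a cis-fused decalin with H-5, CH3-20 and CO2H-19 on one face and the C9 chain and CH3-18 on the other; the (S)-antipode of the step 7 catalyst is assumed to expose the required enone face, and the (R)-antipode is taken if the sense proves opposite.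

**Route**

Step 1
Reactants: 1 (S)-citronellol
Product: 2 tert-butyl{[(3S)-3,7-dimethyloct-6-en-1-yl]oxy}dimethylsilane
Conditions: TBSCl, imidazole, DMF, rt
Reagents that add atoms: tert-butyldimethylsilyl chloride, CC(C)(C)[Si](C)(C)Cl
Why: Imidazole-promoted O-silylation of the primary alcohol should be clean and masks O15 through the organometallic, oxidation and Lewis acid steps.

Step 2
Reactants: 2 tert-butyl{[(3S)-3,7-dimethyloct-6-en-1-yl]oxy}dimethylsilane
Product: 5 (4S)-6-(tert-butyldimethylsilyloxy)-4-methylhexan-1-ol, via secondary ozonide 3 (not isolated), via aldehyde 4 (not isolated)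
Conditions: O3, CH2Cl2, −78 °C; then NaBH4, MeOH, −78 °C → rt
Reagents that add atoms: ozone, [O-][O+]=O
Why: Ozonolysis of the only alkene with hydride work-up should give the primary alcohol at C9 and leaves the remote C13 stereocentre untouched.

Step 3
Reactants: 5 (4S)-6-(tert-butyldimethylsilyloxy)-4-methylhexan-1-ol
Product: 6 {[(3S)-6-bromo-3-methylhexyl]oxy}(tert-butyl)dimethylsilane
Conditions: CBr4, PPh3, CH2Cl2, 0 °C
Reagents that add atoms: carbon tetrabromide, BrC(Br)(Br)Br
Why: Appel bromination is an SN2 displacement at a primary carbon and should tolerate the silyl ether at 0 °C.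

Step 4
Reactants: 6 {[(3S)-6-bromo-3-methylhexyl]oxy}(tert-butyl)dimethylsilane
Product: 8 (7S)-9-(tert-butyldimethylsilyloxy)-7-methylnon-1-en-3-ol as both C3 epimers, via Grignard reagent 7 (not isolated)
Conditions: Mg, THF, 40 °C; then acrolein, −78 °C; aq. NH4Cl
Reagents that add atoms: acrolein, C=CC=O
Why: Grignard 1,2-addition to the enal should form the C9–C8 bond and bring in C6–C8; the new carbinol centre is uncontrolled and is erased in step 5.

Step 5
Reactants: 8 (7S)-9-(tert-butyldimethylsilyloxy)-7-methylnon-1-en-3-ol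
Product: 9 (7S)-9-(tert-butyldimethylsilyloxy)-7-methylnon-1-en-3-one
Conditions: IBX, DMSO, rt
Reagents that add atoms: none
Why: Hypervalent-iodine oxidation of the allylic alcohol under neutral conditions should give the vinyl ketone without base-induced conjugate addition or polymerisation.

Step 6
Reactants: 9 (7S)-9-(tert-butyldimethylsilyloxy)-7-methylnon-1-en-3-one
Product: 10 (3S,6Z)-1-(tert-butyldimethylsilyloxy)-3-methyl-7-(triisopropylsilyloxy)nona-6,8-diene
Conditions: TIPSOTf, Et3N, CH2Cl2, −78 → 0 °C
Reagents that add atoms: triisopropylsilyl trifluoromethanesulfonate, CC(C)[Si](C(C)C)(C(C)C)OS(=O)(=O)C(F)(F)F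
Why: Soft enolisation and O-silylation at the only enolisable position (C9) should give the 2-silyloxydiene, the Z enol ether being favoured because C11 then lies cis to oxygen and not to the vinyl carbon (allylic strain).

Step 7
Reactants: 10 (3S,6Z)-1-(tert-butyldimethylsilyloxy)-3-methyl-7-(triisopropylsilyloxy)nona-6,8-diene; 11 3-methylcyclohex-2-en-1-one
Product: 12 cis-fused cycloadduct, 15-(tert-butyldimethylsilyloxy)-8-(triisopropylsilyloxy)-17,18,19-trinorlabd-7-en-4-one (H-5 syn to CH3-20, C9 chain anti to CH3-20, 13S)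
Conditions: (S)-3,3-diphenyl-1-(o-tolyl)tetrahydro-1H,3H-pyrrolo[1,2-c][1,3,2]oxazaborole (20 mol%), AlBr3 (16 mol%), 11 (1.5 equiv), CH2Cl2, −78 → −40 °C
Reagents that add atoms: none
Why: Proposed new method: an enantioselective, Lewis-acid-catalysed hindered Diels–Alder reaction in which the AlBr3-activated oxazaborolidinium binds the C4 carbonyl of 11 (lone pair syn to C5–H) and the nucleophilic terminus C9 of the 2-silyloxydiene attacks the β-carbon C10 in a strongly asynchronous endo [4+2] transition state (Mukaiyama–Michael-like C9–C10 bond first, C5–C6 bond following within the same ion pair, silicon staying on O8); the closest known reactions are the AlBr3/AlMe3-promoted cycloadditions of 2-silyloxydienes to 3-methylcyclohex-2-enone, which build the same quaternary carbon without absolute control, and the cationic oxazaborolidine-catalysed Diels–Alder reactions of cyclohexenone and of methyl-substituted quinones, which form angular methyl centres β to the bound carbonyl with high enantioselectivity. Ring B is closed as the six-membered ring of an intermolecular [4+2] cycloaddition (in the stepwise limit a 6-endo-trig attack of the C5 enolate carbon on C6). The cis fusion (H-5 syn to CH3-20) follows from suprafacial addition across the ring-bound C5=C10 bond; C9 is set by the endo position of the C4 carbonyl together with the Z enol ether geometry, which places C11 outside and hence anti to CH3-20; the absolute configuration of C5, C9 and C10 comes from the catalyst, which shields one face of the bound enone. The regioselectivity needed (C9 to C10, not to C5) is secured by the 2-silyloxy group, which makes C9 the nucleophilic terminus and overrides the weak opposite bias of the C9 alkyl group. The triisopropylsilyl enol ether is chosen because it survives strong Lewis acids and leaves the C8 and C4 carbonyl groups differentiated in the product.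

Step 8
Reactants: 12 cis-fused cycloadduct
Product: 14 C3=C4 enol triflate of 12, via potassium enolate 13 (not isolated)
Conditions: KN(SiMe3)2, THF, −78 °C; then PhNTf2, −78 → 0 °C
Reagents that add atoms: N-phenylbis(trifluoromethanesulfonimide), O=S(=O)(N(c1ccccc1)S(=O)(=O)C(F)(F)F)C(F)(F)F
Why: Kinetic deprotonation by the hindered amide base occurs at the C3 methylene and not at the tertiary C5–H next to the quaternary C10, and enol triflate formation then removes the C4 carbonyl so that the cis ring fusion can no longer epimerise.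

Step 9
Reactants: 14 C3=C4 enol triflate of 12
Product: 15 2-(trimethylsilyl)ethyl 15-(tert-butyldimethylsilyloxy)-8-(triisopropylsilyloxy)-17,18-dinorlabda-3,7-dien-19-oate (cis-fused)
Conditions: Pd(OAc)2 (10 mol%), dppf, CO (1 atm), Et3N, Me3SiCH2CH2OH, DMF, 60 °C
Reagents that add atoms: carbon monoxide, [C-]#[O+]; 2-(trimethylsilyl)ethanol, C[Si](C)(C)CCO
Why: Palladium-catalysed alkoxycarbonylation of the enol triflate (oxidative addition, CO insertion, alcoholysis) should install C19 as an ester whose later cleavage by fluoride needs no attack at the hindered carbonyl.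

Step 10
Reactants: 15 dienyl ester
Product: 17 2-(trimethylsilyl)ethyl 15-(tert-butyldimethylsilyloxy)-8-(triisopropylsilyloxy)-17-norlabd-7-en-19-oate (cis-fused; ester syn to CH3-20), via lithium ester enolate 16 (not isolated)
Conditions: Li, NH3(l)/THF, t-BuOH (1 equiv), −78 °C; isoprene; then MeI, −78 → −33 °C
Reagents that add atoms: iodomethane, CI
Why: Birch-type reductive alkylation reduces the enoate to the C4 ester enolate, which MeI should methylate anti to the 1,3-related axial CH3-20 (equatorial attack in the cis-decalin conformer that keeps the C9 chain equatorial), so the ester ends syn to CH3-20 and H-5 as required, while the isolated silyl enol ether is not reduced.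

Step 11
Reactants: 17 C4-methylated ester
Product: 18 2-(trimethylsilyl)ethyl 15-hydroxy-8-oxo-17-norlabdan-19-oate (cis-fused)
Conditions: HF·pyridine, pyridine, THF, 0 °C → rt
Reagents that add atoms: none
Why: Protodesilylation of the silyl enol ether (protonation at C7) and cleavage of the primary silyl ether by HF under non-basic conditions should unveil the C8 ketone and O15–H without epimerising the now enolisable C9 and without touching the trimethylsilylethyl ester.

Step 12
Reactants: 18 keto alcohol
Product: 19 2-(trimethylsilyl)ethyl (4S,5S,9R,10R,13S)-15-hydroxylabd-8(17)-en-19-oate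
Conditions: Zn, CH2Br2, TiCl4, THF/CH2Cl2, 0 °C → rt (excess reagent)
Reagents that add atoms: dibromomethane, BrCBr
Why: Takai–Lombardo methylenation is non-basic and suited to hindered, epimerisable ketones, so the C8 ketone should become the exocyclic alkene with C9 intact, the free alcohol only consuming excess reagent.

Step 13
Reactants: 20 caffeic acid
Product: 22 (E)-3-[3,4-bis(tert-butyldimethylsilyloxy)phenyl]prop-2-enoic acid, via tris-silyl derivative 21 (not isolated)
Conditions: TBSCl, imidazole, DMF, rt; then AcOH, THF/H2O, rt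
Reagents that add atoms: tert-butyldimethylsilyl chloride, CC(C)(C)[Si](C)(C)Cl
Why: Exhaustive silylation followed by selective hydrolysis of the labile silyl ester should give the catechol-protected acid, aryl silyl ethers being stable to dilute acetic acid.

Step 14
Reactants: 19 hydroxy ester; 22 protected caffeic acid
Product: 23 2-(trimethylsilyl)ethyl (4S,5S,9R,10R,13S)-15-{(E)-3-[3,4-bis(tert-butyldimethylsilyloxy)phenyl]prop-2-enoyloxy}labd-8(17)-en-19-oate
Conditions: DCC, DMAP (cat.), CH2Cl2, 0 °C → rt
Reagents that add atoms: none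
Why: Steglich esterification (carbodiimide activation, acyl transfer by DMAP) of the unhindered primary alcohol should proceed cleanly while the C19 carboxyl is masked as its ester.

Step 15
Reactants: 23 protected ester
Product: 24 target, (4S,5S,9R,10R,13S)-15-[(E)-3-(3,4-dihydroxyphenyl)prop-2-enoyloxy]labd-8(17)-en-19-oic acid
Conditions: Bu4NF, THF, argon, 0 °C → rt; then AcOH
Reagents that add atoms: none
Why: Fluoride cleaves the two aryl silyl ethers and triggers β-elimination of the trimethylsilylethyl ester (ethene and Me3SiF leave), which frees the hindered C19 acid without hydrolysis and should leave the cinnamate ester and both alkenes untouched.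

**Compound list**

1 | (S)-citronellol, (3S)-3,7-dimethyloct-6-en-1-ol | CC(C)=CCC[C@H](C)CCO | starting material
2 | tert-butyl{[(3S)-3,7-dimethyloct-6-en-1-yl]oxy}dimethylsilane | CC(C)=CCC[C@H](C)CCO[Si](C)(C)C(C)(C)C | intermediate
3 | secondary ozonide of 2 (1,2,4-trioxolane, both epimers at the ring CH) | CC1(C)OOC(CC[C@H](C)CCO[Si](C)(C)C(C)(C)C)O1 | intermediate
4 | (4S)-6-(tert-butyldimethylsilyloxy)-4-methylhexanal | O=CCC[C@H](C)CCO[Si](C)(C)C(C)(C)C | intermediate
5 | (4S)-6-(tert-butyldimethylsilyloxy)-4-methylhexan-1-ol | OCCC[C@H](C)CCO[Si](C)(C)C(C)(C)C | intermediate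
6 | {[(3S)-6-bromo-3-methylhexyl]oxy}(tert-butyl)dimethylsilane | BrCCC[C@H](C)CCO[Si](C)(C)C(C)(C)C | intermediate
7 | [(4S)-6-(tert-butyldimethylsilyloxy)-4-methylhexyl]magnesium bromide | Br[Mg]CCC[C@H](C)CCO[Si](C)(C)C(C)(C)C | intermediate
8 | (7S)-9-(tert-butyldimethylsilyloxy)-7-methylnon-1-en-3-ol (both C3 epimers) | C=CC(O)CCC[C@H](C)CCO[Si](C)(C)C(C)(C)C | intermediate
9 | (7S)-9-(tert-butyldimethylsilyloxy)-7-methylnon-1-en-3-one | C=CC(=O)CCC[C@H](C)CCO[Si](C)(C)C(C)(C)C | intermediate
10 | (3S,6Z)-1-(tert-butyldimethylsilyloxy)-3-methyl-7-(triisopropylsilyloxy)nona-6,8-diene | C=C/C(O[Si](C(C)C)(C(C)C)C(C)C)=C/CC[C@H](C)CCO[Si](C)(C)C(C)(C)C | intermediate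
11 | 3-methylcyclohex-2-en-1-one | CC1=CC(=O)CCC1 | starting material
12 | cis-fused cycloadduct, 15-(tert-butyldimethylsilyloxy)-8-(triisopropylsilyloxy)-17,18,19-trinorlabd-7-en-4-one (H-5 syn to CH3-20; C9 chain anti to CH3-20; 13S) | CC(C)[Si](C(C)C)(C(C)C)OC1=CC[C@H]2[C@](C)(CCCC2=O)[C@@H]1CC[C@H](C)CCO[Si](C)(C)C(C)(C)C | intermediate
13 | potassium C3=C4 enolate of 12 | CC(C)[Si](C(C)C)(C(C)C)OC1=CC[C@H]2[C@](C)(CCC=C2[O-])[C@@H]1CC[C@H](C)CCO[Si](C)(C)C(C)(C)C.[K+] | intermediate
14 | C3=C4 enol triflate of 12 | CC(C)[Si](C(C)C)(C(C)C)OC1=CC[C@H]2[C@](C)(CCC=C2OS(=O)(=O)C(F)(F)F)[C@@H]1CC[C@H](C)CCO[Si](C)(C)C(C)(C)C | intermediate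
15 | 2-(trimethylsilyl)ethyl 15-(tert-butyldimethylsilyloxy)-8-(triisopropylsilyloxy)-17,18-dinorlabda-3,7-dien-19-oate (cis-fused) | CC(C)[Si](C(C)C)(C(C)C)OC1=CC[C@H]2[C@](C)(CCC=C2C(=O)OCC[Si](C)(C)C)[C@@H]1CC[C@H](C)CCO[Si](C)(C)C(C)(C)C | intermediate
16 | lithium ester enolate (C4=C19) formed from 15 | CC(C)[Si](C(C)C)(C(C)C)OC1=CC[C@H]2[C@](C)(CCCC2=C([O-])OCC[Si](C)(C)C)[C@@H]1CC[C@H](C)CCO[Si](C)(C)C(C)(C)C.[Li+] | intermediate
17 | 2-(trimethylsilyl)ethyl 15-(tert-butyldimethylsilyloxy)-8-(triisopropylsilyloxy)-17-norlabd-7-en-19-oate (cis-fused; ester syn to CH3-20, CH3-18 anti) | CC(C)[Si](C(C)C)(C(C)C)OC1=CC[C@H]2[C@](C)(CCC[C@]2(C)C(=O)OCC[Si](C)(C)C)[C@@H]1CC[C@H](C)CCO[Si](C)(C)C(C)(C)C | intermediate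
18 | 2-(trimethylsilyl)ethyl 15-hydroxy-8-oxo-17-norlabdan-19-oate (cis-fused, configuration as in 24) | O=C1CC[C@H]2[C@](C)(CCC[C@]2(C)C(=O)OCC[Si](C)(C)C)[C@@H]1CC[C@H](C)CCO | intermediate
19 | 2-(trimethylsilyl)ethyl (4S,5S,9R,10R,13S)-15-hydroxylabd-8(17)-en-19-oate | C=C1CC[C@H]2[C@](C)(CCC[C@]2(C)C(=O)OCC[Si](C)(C)C)[C@@H]1CC[C@H](C)CCO | intermediate
20 | caffeic acid | O=C(O)/C=C/c1ccc(O)c(O)c1 | starting material
21 | tert-butyldimethylsilyl (E)-3-[3,4-bis(tert-butyldimethylsilyloxy)phenyl]prop-2-enoate | CC(C)(C)[Si](C)(C)OC(=O)/C=C/c1ccc(O[Si](C)(C)C(C)(C)C)c(O[Si](C)(C)C(C)(C)C)c1 | intermediate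
22 | (E)-3-[3,4-bis(tert-butyldimethylsilyloxy)phenyl]prop-2-enoic acid | O=C(O)/C=C/c1ccc(O[Si](C)(C)C(C)(C)C)c(O[Si](C)(C)C(C)(C)C)c1 | intermediate
23 | 2-(trimethylsilyl)ethyl (4S,5S,9R,10R,13S)-15-{(E)-3-[3,4-bis(tert-butyldimethylsilyloxy)phenyl]prop-2-enoyloxy}labd-8(17)-en-19-oate | C=C1CC[C@H]2[C@](C)(CCC[C@]2(C)C(=O)OCC[Si](C)(C)C)[C@@H]1CC[C@H](C)CCOC(=O)/C=C/c1ccc(O[Si](C)(C)C(C)(C)C)c(O[Si](C)(C)C(C)(C)C)c1 | intermediate
24 | (4S,5S,9R,10R,13S)-15-[(E)-3-(3,4-dihydroxyphenyl)prop-2-enoyloxy]labd-8(17)-en-19-oic acid | C=C1CC[C@H]2[C@](C)(CCC[C@]2(C)C(=O)O)[C@@H]1CC[C@H](C)CCOC(=O)/C=C/c1ccc(O)c(O)c1 | target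

**Step count**

Total steps: 15. Longest linear sequence: 14 steps (steps 1–12, 14, 15).

**Steps most likely to fail**

1. Step 7 (proposed new method). The chiral Lewis acid may turn over slowly on the β,β-disubstituted enone, so that silyl transfer, hydrolysis of the dienol ether or arrest at the open Mukaiyama–Michael stage compete. It may also discriminate the enone faces poorly, which would give two ring diastereomers that the remote C13 centre makes hard to separate. The fallback uses known chemistry and moves absolute control from the catalyst to the dienophile. It sets out from diene 10. The known building block (R)-5-(tert-butyldimethylsilyloxy)cyclohex-2-en-1-one is treated with MeLi to give the tertiary allylic alcohol (5R)-5-(tert-butyldimethylsilyloxy)-1-methylcyclohex-2-en-1-ol F1. Oxidative 1,3-transposition with pyridinium chlorochromate, [C5H5NH][CrO3Cl], then gives (S)-5-(tert-butyldimethylsilyloxy)-3-methylcyclohex-2-en-1-one F2. F2 and 10 are combined under the achiral mixed Lewis acid AlBr3/AlMe3, the established conditions for cycloadditions of 2-silyloxydienes to 3-methylcyclohexenones. The diene should add anti to the C2 silyloxy group, as is general for 5-substituted cyclohexenones, giving the C2-silyloxy cycloadduct F3. DBU eliminates the β-silyloxy group (E1cB) to the C2=C3 enone F4. Conjugate reduction with LiBH(s-Bu)3 gives the regiodefined lithium enolate F5, and PhNTf2 traps it as enol triflate 14, where the route is rejoined.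

2. Step 10. Methylation may pass through the ring-flipped cis-decalin conformer (C9 chain axial), which would deliver CH3 syn to H-5 and erode the configuration at C4; over-reduction of the ester or protonation of the enolate instead of alkylation may also intervene. The fallback changes the stage at which C4 is made, so that the enolate is alkylated on a ring B without the bulky silyl enol ether next to C9. It sets out from 15. Bu4NF buffered with AcOH at low temperature should cleave only the silyl enol ether to give the 8-oxo enoate F6. Zn/CH2Br2/TiCl4 methylenation gives the 8(17)-ene enoate F7. Li/NH3 reduction gives the lithium ester enolate F8, and MeI gives the C4-methylated silyl ether F9. HF·pyridine then removes the primary silyl ether and returns to 19.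

3. Step 12. Carbonyl methylenation at the hindered C8 ketone may be slow, the free hydroxyl may quench the reagent, and Lewis-acid-induced enolisation may cost the configuration at C9. The fallback is a two-step Peterson olefination and sets out from 18. Addition of Me3SiCH2MgCl premixed with CeCl3 (a weakly basic organocerium reagent that adds to enolisable, hindered ketones) gives the β-hydroxysilane F10. HF·pyridine then induces elimination to the exocyclic alkene and returns to 19.

**Further compounds**

F1 | step 7 | (5R)-5-(tert-butyldimethylsilyloxy)-1-methylcyclohex-2-en-1-ol (both C1 epimers) | CC1(O)C=CC[C@@H](O[Si](C)(C)C(C)(C)C)C1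
F2 | step 7 | (S)-5-(tert-butyldimethylsilyloxy)-3-methylcyclohex-2-en-1-one | CC1=CC(=O)C[C@@H](O[Si](C)(C)C(C)(C)C)C1
F3 | step 7 | C2-silyloxy analogue of cycloadduct 12 (C2 silyloxy group syn to CH3-20) | CC(C)[Si](C(C)C)(C(C)C)OC1=CC[C@H]2[C@](C)(C[C@H](O[Si](C)(C)C(C)(C)C)CC2=O)[C@@H]1CC[C@H](C)CCO[Si](C)(C)C(C)(C)C
F4 | step 7 | C2=C3 enone derived from F3 | CC(C)[Si](C(C)C)(C(C)C)OC1=CC[C@H]2[C@](C)(CC=CC2=O)[C@@H]1CC[C@H](C)CCO[Si](C)(C)C(C)(C)C
F5 | step 7 | lithium C3=C4 enolate from F4 | CC(C)[Si](C(C)C)(C(C)C)OC1=CC[C@H]2[C@](C)(CCC=C2[O-])[C@@H]1CC[C@H](C)CCO[Si](C)(C)C(C)(C)C.[Li+]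
F6 | step 10 | 2-(trimethylsilyl)ethyl 15-(tert-butyldimethylsilyloxy)-8-oxo-17,18-dinorlabd-3-en-19-oate (cis-fused) | O=C1CC[C@H]2[C@](C)(CCC=C2C(=O)OCC[Si](C)(C)C)[C@@H]1CC[C@H](C)CCO[Si](C)(C)C(C)(C)C
F7 | step 10 | 2-(trimethylsilyl)ethyl 15-(tert-butyldimethylsilyloxy)-18-norlabda-3,8(17)-dien-19-oate (cis-fused) | C=C1CC[C@H]2[C@](C)(CCC=C2C(=O)OCC[Si](C)(C)C)[C@@H]1CC[C@H](C)CCO[Si](C)(C)C(C)(C)C
F8 | step 10 | lithium ester enolate (C4=C19) from F7 | C=C1CC[C@H]2[C@](C)(CCCC2=C([O-])OCC[Si](C)(C)C)[C@@H]1CC[C@H](C)CCO[Si](C)(C)C(C)(C)C.[Li+]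
F9 | step 10 | 15-O-tert-butyldimethylsilyl ether of 19 | C=C1CC[C@H]2[C@](C)(CCC[C@]2(C)C(=O)OCC[Si](C)(C)C)[C@@H]1CC[C@H](C)CCO[Si](C)(C)C(C)(C)C
F10 | step 12 | 8-hydroxy-8-(trimethylsilylmethyl) adduct of 18 (either C8 epimer) | OC1(C[Si](C)(C)C)CC[C@H]2[C@](C)(CCC[C@]2(C)C(=O)OCC[Si](C)(C)C)[C@@H]1CC[C@H](C)CCO
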